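**Retrosynthetic overview**

1. Target ⇐ C10,C20-epoxide (cleavage of the furfurylic C10–O bond) ⇐ tetracyclic dienone. Both C10 (furfurylic CH) and C20 (carbinol carbon) are stored in one tetrasubstituted alkene C10=C20 and are set from it at the end.
2. C10=C20 ⇐ intramolecular McMurry coupling of the ring A ketone (C20) with a 2-furyl ketone (C10), a reductive union of two carbonyl carbons that closes ring B. Enabling feature: C20 is the hub of rings A, B and C and both of its ring A neighbours (spiro carbon C3 and methyl-bearing C18) are quaternary. The C20 ketone therefore cannot enolise, the alkene cannot migrate, and the axial C4H2–O and C18–CH3 groups leave only one face of C10=C20 open.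
3. Ring C ⇐ Friedel–Crafts acylation of furan carbon C15 by the C16 acid. Lactone ring D and the C17–C16 arm ⇐ ozonolysis of a bicyclo[4.3.1]decenone whose temporary four-carbon bridge (from (Z)-1,4-dichlorobut-2-ene) forces the quaternary carbons C3 and C18 cis.
4. Ring A ⇐ copper-catalysed enantioselective Me2Zn addition to 4,4-dimethoxycyclohexa-2,5-dienone (C19, the only stereocentre made by catalysis). C18, C3, C20, C10 and C1 are relayed from it by substrate control.
5. Order of ring formation: A (bought) → temporary cycloheptene bridge → D → B (key step) → C. Furan ring E is bought as furfural.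

Key step: step 11

Remark on locants: C1 = CH–OAc; C2 = ring CH2; C3 = spiro quaternary carbon; C4 = lactone CH2–O; C6 = lactone C=O; C7=C8 = lactone alkene; C9 = allylic CH2; C10 = furfurylic CH; C11 (on C10), C13, C14, C15 (on C16) = furan carbons; C16 = ketone; C17 = CH2 next to it; C18 = quaternary C–CH3; C19 = CH–CH3; C20 = C–OH. Ring A = C1–C2–C3–C20–C18–C19, ring B = C3–C7–C8–C9–C10–C20, ring C = C10–C11–C15–C16–C17–C18–C20, ring D = lactone, ring E = furan.

Assumption: compounds 1, 6 and 12 and all reagents are taken as commercial. The C18 epimers of 5 and the C7 epimers of 15 to 18 are carried as mixtures because these centres are planarised later.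

**Route**

Step 1
Reactants: 1 4,4-dimethoxycyclohexa-2,5-dien-1-one
Product: 2 (S)-4,4-dimethoxy-5-methylcyclohex-2-en-1-one
Conditions: Me2Zn, Cu(OTf)2 (cat.), chiral binaphthol/bis(1-phenylethyl)amine phosphoramidite (cat., the enantiomer that gives the S product), toluene, −25 °C
Reagents that add atoms: dimethylzinc C[Zn]C
Why: Copper-catalysed asymmetric conjugate addition (desymmetrisation of a quinone monoketal with a dialkylzinc) should add one methyl group to one of the two enantiotopic faces of an enone arm under control of the chiral ligand, which sets C19 as the only stereocentre made by catalysis.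

Step 2
Reactants: 2 (S)-4,4-dimethoxy-5-methylcyclohex-2-en-1-one
Product: 3 (S)-2-iodo-4,4-dimethoxy-5-methylcyclohex-2-en-1-one
Conditions: I2, pyridine, CH2Cl2, 0 to 23 °C
Reagents that add atoms: iodine II
Why: α-Iodination of an enone by the iodine/pyridine addition–elimination sequence is standard for 4,4-disubstituted cyclohexenones and leaves the ketal and C19 untouched.

Step 3
Reactants: 3 (S)-2-iodo-4,4-dimethoxy-5-methylcyclohex-2-en-1-one
Product: 4 (S)-2-(hydroxymethyl)-4,4-dimethoxy-5-methylcyclohex-2-en-1-one
Conditions: Bu3SnCH2OH, Pd(PPh3)4 (cat.), dioxane, 90 °C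
Reagents that add atoms: (tributylstannyl)methanol CCCC[Sn](CCCC)(CCCC)CO
Why: Stille coupling of the α-iodoenone should transfer the hydroxymethyl group (the future C4H2–O) from tin in preference to butyl and tolerates the free alcohol.

Step 4
Reactants: 4 (S)-2-(hydroxymethyl)-4,4-dimethoxy-5-methylcyclohex-2-en-1-one
Product: 5 (5S,6S)-2-(hydroxymethyl)-4,4-dimethoxy-5,6-dimethylcyclohex-2-en-1-one
Conditions: LiN(i-Pr)2 (2.2 equiv), THF, −78 °C; MeI
Reagents that add atoms: iodomethane CI
Why: Enolate alkylation: once the alcohol is deprotonated the only acidic position is C18 (C1 is a ketal and C3 is sp2), so the cross-conjugated enolate is methylated there, and the configuration of this centre is of no consequence because it is planarised again in step 5.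

Step 5
Reactants: 5 (5S,6S)-2-(hydroxymethyl)-4,4-dimethoxy-5,6-dimethylcyclohex-2-en-1-one; 6 (Z)-1,4-dichlorobut-2-ene
Product: 7 (5S,6S)-6-[(Z)-4-chlorobut-2-en-1-yl]-2-(hydroxymethyl)-4,4-dimethoxy-5,6-dimethylcyclohex-2-en-1-one
Conditions: LiN(i-Pr)2 (2.2 equiv), THF, −78 °C; 6 (excess), −78 to −20 °C
Reagents that add atoms: none
Why: Enolate alkylation with the allylic chloride should occur on the face opposite to the neighbouring C19 methyl group (1,2-induction, that methyl being held pseudo-axial by allylic strain), which sets the quaternary carbon C18 with the C17 chain trans to the C19 methyl.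

Step 6
Reactants: 7 (5S,6S)-6-[(Z)-4-chlorobut-2-en-1-yl]-2-(hydroxymethyl)-4,4-dimethoxy-5,6-dimethylcyclohex-2-en-1-one
Product: 9 1-(hydroxymethyl)-8,8-dimethoxy-6,7-dimethylbicyclo[4.3.1]dec-3-en-10-one (C7 methyl on the face away from the butene bridge), via alkoxide enolate 8 (not isolated)
Conditions: NaH (1.0 equiv), THF, 0 °C; LiBH(s-Bu)3 (L-Selectride), −78 to 40 °C
Reagents that add atoms: none
Why: Reductive alkylation: conjugate hydride addition to the β-unsubstituted enone gives the C3 enolate regiospecifically and its intramolecular SN2 attack on the (Z)-allylic chloride closes the seven-membered ring of an alpha,alpha'-annulation, which can only form cis across the ketone, so the quaternary carbon C3 is set with C7 on the face of C17 and C4 on the face of the C18 methyl.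

Step 7
Reactants: 9 1-(hydroxymethyl)-8,8-dimethoxy-6,7-dimethylbicyclo[4.3.1]dec-3-en-10-one
Product: 11 spirolactone keto ester (ring A with C20 ketone; γ-lactone spiro at C3; C18 bearing CH3 and CH2CO2CH3; C1 dimethyl ketal), via lactol aldehyde 10 (not isolated)
Conditions: O3, NaOH, MeOH/CH2Cl2, −78 °C
Reagents that add atoms: ozone [O-][O+]=O; methanol CO
Why: Ozonolysis in methanolic NaOH should cleave the bridge alkene and oxidise both ends to the carboxyl level, the C6 end being trapped by the C4 hydroxyl as lactol 10 and oxidised to the γ-lactone while the C16 end becomes the methyl ester, with no stereocentre affected.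

Step 8
Reactants: 12 furfural
Product: 13 racemic 1-(furan-2-yl)prop-2-en-1-ol
Conditions: CH2=CHMgBr, THF, −78 °C
Reagents that add atoms: vinylmagnesium bromide C=C[Mg]Br
Why: Grignard addition of the vinyl reagent to the aldehyde gives the allylic alcohol, whose stereocentre is removed in step 9.

Step 9
Reactants: 13 racemic 1-(furan-2-yl)prop-2-en-1-ol
Product: 14 1-(furan-2-yl)prop-2-en-1-one
Conditions: MnO2, CH2Cl2, 23 °C
Reagents that add atoms: none
Why: MnO2 oxidation of the allylic and furfurylic alcohol should give the aryl vinyl ketone, which is used at once because it polymerises on storage.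

Step 10
Reactants: 11 spirolactone keto ester; 14 1-(furan-2-yl)prop-2-en-1-one
Product: 15 diketone (11 carrying a 3-(furan-2-yl)-3-oxopropyl group on lactone carbon C7; both C7 epimers)
Conditions: LiN(i-Pr)2, THF, −78 °C; 14; then AcOH
Reagents that add atoms: none
Why: Michael addition: the lactone CH2 (C7) is the only readily enolisable site (the C20 ketone has no α-hydrogen and the ester CH2 is neopentylic and less acidic) and its lithium enolate should add to the unsubstituted β-carbon of the aryl vinyl ketone, the C7 epimers converging in step 12.

Step 11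
Reactants: 15 diketone
Product: 17 tricyclic alkene (rings A, B and D; tetrasubstituted C10=C20 with furan-2-yl on C10; saturated lactone; methyl ester; C1 dimethyl ketal), via titanium pinacolate 16 (not isolated)
Conditions: TiCl3(DME)1.5, Zn–Cu couple, DME, reflux, slow addition of 15 at high dilution
Reagents that add atoms: none
Why: Low-valent titanium should reduce the 2-furyl ketone (the most easily reduced carbonyl) to a titanium ketyl, which adds to the titanium-bound ring A ketone to give pinacolate 16, and the titanium surface then removes both oxygens to leave the C10=C20 alkene. The closest known reaction type is the intramolecular McMurry coupling of 1,6-diketones to tetrasubstituted cyclohexenes, a reductive union of two carbonyl carbons of like polarity. Ring B is closed in the 6-exo mode (ketyl carbon C10 onto the C20 carbonyl through the tether C9–C8–C7–C3). No stereocentre is created: C10 and C20 become sp2 and are set later from this alkene (C20 in step 17, C10 in step 18), and the C7 epimers are removed in step 12. The step needs ketone–ketone coupling to win over attack on the lactone, ester and ketal and over intermolecular pinacol formation; this is secured by the far slower reduction of esters, by the absence of any α-hydrogen at C20 (C3 and C18 are quaternary, so no enolisation or aldol path exists) and by slow addition at high dilution.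

Step 12
Reactants: 17 tricyclic alkene
Product: 19 tricyclic diene (17 with the endocyclic C7=C8 double bond of the unsaturated lactone), via phenylselenyl lactone 18 (not isolated)
Conditions: LiN(i-Pr)2, THF, −78 °C; PhSeBr; then H2O2, pyridine, CH2Cl2, 0 °C
Reagents that add atoms: none
Why: α-Selenenylation of the lactone enolate followed by selenoxide syn-elimination, which can only run toward C8 because C3 is quaternary, should install the C7=C8 double bond and remove the C7 stereocentre.

Step 13
Reactants: 19 tricyclic diene
Product: 21 keto acid (C1 ketone; C16 carboxylic acid; lactone D; C7=C8; C10=C20 with furan-2-yl), via hydroxy diacid 20 (not isolated)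
Conditions: LiOH, THF/H2O, 23 °C; then 1 M HCl, 23 °C
Reagents that add atoms: water O
Why: Ester saponification (the lactone opens to 20 and recloses on acidification) and acid hydrolysis of the dimethyl ketal should unmask the C16 acid and the C1 ketone, C19 staying in its more stable equatorial configuration even if the ketone enolises.

Step 14
Reactants: 21 keto acid
Product: 23 tetracyclic dienone (rings A to E closed; C1 and C16 ketones; C7=C8 and C10=C20), via acid chloride 22 (not isolated)
Conditions: 1-chloro-N,N,2-trimethylprop-1-en-1-amine, CH2Cl2, 0 °C; then SnCl4, CH2Cl2, −78 °C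
Reagents that add atoms: none
Why: Intramolecular Friedel–Crafts acylation of the furan: the acylium ion tethered at C18 can reach only the β-carbon C15 (seven-membered ring C), and neutral acid chloride formation with low-temperature SnCl4 activation should spare the acid-sensitive 2-alkenylfuran.

Step 15
Reactants: 23 tetracyclic dienone
Product: 24 C1 alcohol (hydroxyl axial; cis to C4 and to the C18 and C19 methyl groups)
Conditions: NaBH4, MeOH/CH2Cl2, −40 °C
Reagents that add atoms: none
Why: Hydride reduction of the unconjugated C1 ketone should occur by equatorial attack from the face opposite to the syn-axial C4H2–O and C18 methyl groups, giving the axial alcohol cis to them, while the neopentylic, vinylogous C16 ketone and the enoate react more slowly.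

Step 16
Reactants: 24 C1 alcohol
Product: 25 C1 acetate
Conditions: Ac2O, pyridine, DMAP (cat.), CH2Cl2, 23 °C
Reagents that add atoms: acetic anhydride CC(=O)OC(C)=O
Why: DMAP-catalysed acylation of the only hydroxyl group should give the acetate with retention at C1.

Step 17
Reactants: 25 C1 acetate
Product: 26 C10,C20-epoxide (epoxide oxygen on the face opposite to C4 and the C18 methyl)
Conditions: dimethyldioxirane, acetone/CH2Cl2, −40 °C
Reagents that add atoms: dimethyldioxirane CC1(C)OO1
Why: Electrophilic epoxidation of the tetrasubstituted C10=C20 bond (the γ,δ-bond of the furan-relayed dienone) should occur from the face opposite to the axial C4H2–O and C18 methyl groups, which sets the C20–O bond, the enoate alkene and the acyl-deactivated furan being slower.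

Step 18
Reactants: 26 C10,C20-epoxide
Product: 28 target CNP0329797.2, via samarium dienolate 27 (not isolated)
Conditions: SmI2, THF/MeOH, −78 °C
Reagents that add atoms: none
Why: Proposed new method: single-electron transfer from SmI2 to the C16 ketone should give a ketyl whose electron density is relayed through the furan C15=C11 bond into the furfurylic C10–O bond, so that the epoxide opens to samarium dienolate 27 with the C20 alkoxide retained, and protonation at C10 restores the furan; the closest known reaction type is the SmI2 opening of γ,δ-epoxy-α,β-unsaturated ketones and esters (vinylogous α-alkoxy ketone cleavage), which has not been shown with a furan double bond as the relay; C20 keeps the configuration from step 17 and C10 should be protonated on the face opposite to the bulky samarium alkoxide, the path that keeps furan carbon C11 equatorial on ring B and clear of the axial C4H2–O group, giving H10 anti to the C20 hydroxyl.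

**Compound list**

1 | 4,4-dimethoxycyclohexa-2,5-dien-1-one | COC1(OC)C=CC(=O)C=C1 | starting material
2 | (S)-4,4-dimethoxy-5-methylcyclohex-2-en-1-one | O=C1C=CC(OC)(OC)[C@@H](C)C1 | intermediate
3 | (S)-2-iodo-4,4-dimethoxy-5-methylcyclohex-2-en-1-one | O=C1C(I)=CC(OC)(OC)[C@@H](C)C1 | intermediate
4 | (S)-2-(hydroxymethyl)-4,4-dimethoxy-5-methylcyclohex-2-en-1-one | O=C1C(CO)=CC(OC)(OC)[C@@H](C)C1 | intermediate
5 | (5S,6S)-2-(hydroxymethyl)-4,4-dimethoxy-5,6-dimethylcyclohex-2-en-1-one (methyl groups trans; major epimer) | O=C1C(CO)=CC(OC)(OC)[C@@H](C)[C@@H]1C | intermediate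
6 | (Z)-1,4-dichlorobut-2-ene | ClC/C=C\CCl | starting material
7 | (5S,6S)-6-[(Z)-4-chlorobut-2-en-1-yl]-2-(hydroxymethyl)-4,4-dimethoxy-5,6-dimethylcyclohex-2-en-1-one (methyl groups cis) | O=C1C(CO)=CC(OC)(OC)[C@@H](C)[C@]1(C)C/C=C\CCl | intermediate
8 | sodium lithium alkoxide enolate formed from 7 by 1,4-hydride addition (C3 enolate, C4 alkoxide) | [Na+].[Li+].[O-]C1=C(C[O-])CC(OC)(OC)[C@@H](C)[C@]1(C)C/C=C\CCl | intermediate
9 | 1-(hydroxymethyl)-8,8-dimethoxy-6,7-dimethylbicyclo[4.3.1]dec-3-en-10-one (C3 and C18 as bridgeheads, C7 and C17 cis, C19 methyl on the face away from the butene bridge) | O=C1[C@@]2(CO)CC(OC)(OC)[C@@H](C)[C@]1(C)CC=CC2 | intermediate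
10 | lactol aldehyde (C6 lactol closed by the C4 hydroxyl; C16 aldehyde; lactol carbon unassigned) | O=C1[C@@]2(COC(O)C2)CC(OC)(OC)[C@@H](C)[C@]1(C)CC=O | intermediate
11 | spirolactone keto ester (C20 ketone; γ-lactone spiro at C3 with C4H2–O cis to the C18 methyl; C18 bearing CH3 and CH2CO2CH3, the ester arm trans to the C19 methyl; C1 dimethyl ketal) | O=C1[C@@]2(COC(=O)C2)CC(OC)(OC)[C@@H](C)[C@]1(C)CC(=O)OC | intermediate
12 | furfural | O=Cc1ccco1 | starting material
13 | racemic 1-(furan-2-yl)prop-2-en-1-ol | C=CC(O)c1ccco1 | intermediate
14 | 1-(furan-2-yl)prop-2-en-1-one | C=CC(=O)c1ccco1 | intermediate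
15 | diketone: 11 with a 3-(furan-2-yl)-3-oxopropyl group on lactone carbon C7 (both C7 epimers) | O=C1[C@@]2(COC(=O)C2CCC(=O)c3ccco3)CC(OC)(OC)[C@@H](C)[C@]1(C)CC(=O)OC | intermediate
16 | titanium-bound pinacolate of 15 (drawn as the C10,C20-diolate; C7, C10 and C20 unassigned) | COC1(OC)C[C@@]23COC(=O)C2CCC([O-])(c4ccco4)C3([O-])[C@@](C)(CC(=O)OC)[C@@H]1C | intermediate
17 | tricyclic alkene: rings A, B and D with tetrasubstituted C10=C20, furan-2-yl on C10, saturated lactone (both C7 epimers), methyl ester, C1 dimethyl ketal | COC1(OC)C[C@@]23COC(=O)C2CCC(c4ccco4)=C3[C@@](C)(CC(=O)OC)[C@@H]1C | intermediate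
18 | 17 with a phenylselenyl group on C7 | COC1(OC)C[C@@]23COC(=O)C2([Se]c5ccccc5)CCC(c4ccco4)=C3[C@@](C)(CC(=O)OC)[C@@H]1C | intermediate
19 | tricyclic diene: 17 with C7=C8 (ring B a cyclohexa-1,4-diene) | COC1(OC)C[C@@]23COC(=O)C2=CCC(c4ccco4)=C3[C@@](C)(CC(=O)OC)[C@@H]1C | intermediate
20 | ring-opened hydroxy diacid of 19 (C4 hydroxyl, C6 and C16 acids; formed as the dilithium salt) | COC1(OC)C[C@@]2(CO)C(C(=O)O)=CCC(c3ccco3)=C2[C@@](C)(CC(=O)O)[C@@H]1C | intermediate
21 | keto acid: C1 ketone, C16 carboxylic acid, lactone D, C7=C8, C10=C20 with furan-2-yl | O=C1C[C@@]23COC(=O)C2=CCC(c4ccco4)=C3[C@@](C)(CC(=O)O)[C@@H]1C | intermediate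
22 | acid chloride of 21 | O=C1C[C@@]23COC(=O)C2=CCC(c4ccco4)=C3[C@@](C)(CC(=O)Cl)[C@@H]1C | intermediate
23 | tetracyclic dienone: rings A to E, C1 and C16 ketones, C7=C8 and C10=C20 | O=C1C[C@@]23COC(=O)C2=CCC4=C3[C@@](C)(CC(=O)c5ccoc54)[C@@H]1C | intermediate
24 | C1 alcohol of 23 (hydroxyl axial, cis to C4 and to both methyl groups) | O[C@@H]1C[C@@]23COC(=O)C2=CCC4=C3[C@@](C)(CC(=O)c5ccoc54)[C@@H]1C | intermediate
25 | C1 acetate of 24 | CC(=O)O[C@@H]1C[C@@]23COC(=O)C2=CCC4=C3[C@@](C)(CC(=O)c5ccoc54)[C@@H]1C | intermediate
26 | C10,C20-epoxide of 25 (oxygen anti to C4 and the C18 methyl) | CC(=O)O[C@@H]1C[C@@]23COC(=O)C2=CC[C@@]4(O5)[C@]35[C@@](C)(CC(=O)c6ccoc64)[C@@H]1C | intermediate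
27 | samarium dienolate (drawn as the dianion: C20 alkoxide, C10=C11 exocyclic, C15=C16 enolate) | CC(=O)O[C@@H]1C[C@@]23COC(=O)C2=CCC2=C4OC=CC4=C([O-])C[C@@](C)([C@@H]1C)[C@@]23[O-] | intermediate
28 | target CNP0329797.2 | CC(=O)O[C@@H]1C[C@@]23COC(=O)C2=CC[C@H]2c4occc4C(=O)C[C@@](C)([C@@H]1C)[C@@]23O | target

**Count and risks**

Total step count: 18. Longest linear sequence: 16 steps (steps 1 to 7 and 10 to 18); steps 8 and 9 make the furan fragment.

The three steps most likely to fail:

Step 18 (proposed new method). Electron transfer may be diverted into plain reduction of the C16 ketone or of the enoate before the C10–O bond breaks, or the dienolate may be protonated on the wrong face of C10. The fallback uses known chemistry, sets out from epoxide 26 and comes back at 28. It is a titanocene-mediated radical epoxide opening (Cp2TiCl2, Zn, 1,4-cyclohexadiene, THF, 23 °C). Trivalent titanium binds the epoxide oxygen, homolysis gives the more stabilised tertiary furfurylic radical at C10 and leaves the titanium alkoxide on C20. Hydrogen-atom transfer from the diene on the face opposite to the bulky titanocene alkoxide should then give 28 directly, without any new compound.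

Step 11. The titanium ketyl may be lost to intermolecular coupling or to attack on the lactone carbonyl, or deoxygenation of the very hindered pinacolate may stall. The fallback sets out from diketone 15 and comes back at 17. SmI2 with HMPA in THF at −78 °C should close ring B by pinacol coupling to the cis-diol F1. Thiocarbonyldiimidazole and DMAP in refluxing toluene should convert it into the cyclic thionocarbonate F2. P(OMe)3 at 110 °C (Corey–Winter olefination) should then extrude the alkene and give 17.

Step 14. Acid-induced oligomerisation or ring opening of the 2-alkenylfuran, or capture of the acylium ion by the C10=C20 bond, may outrun ring closure. The fallback reverses the polarity (nucleophilic furan, electrophilic ester), sets out from 11 and comes back at 23. Vinylmagnesium bromide adds to commercial 3-bromofuran-2-carbaldehyde to give 1-(3-bromofuran-2-yl)prop-2-en-1-ol F3, and MnO2 gives 1-(3-bromofuran-2-yl)prop-2-en-1-one F4. Michael addition of the lithium enolate of 11 to F4 gives the bromo diketone F5. McMurry coupling, in which the C–Br bond should survive, gives the bromo tricycle F6. Selenenylation gives the selenide F7, and oxidative elimination gives the bromo diene F8. tert-Butyllithium (2 equiv, THF, −100 °C) exchanges bromine for lithium, and the furyllithium attacks the methyl ester (Parham cyclisation) to give the ketal dienone F9. Aqueous HCl in THF removes the ketal and returns to 23.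

Further compounds
F0 | step 18 | none | none
F1 | step 11 | cis-C10,C20-diol from pinacol cyclisation of 15 (C7, C10 and C20 unassigned) | COC1(OC)C[C@@]23COC(=O)C2CCC(O)(c4ccco4)C3(O)[C@@](C)(CC(=O)OC)[C@@H]1C
F2 | step 11 | cyclic thionocarbonate of F1 | COC1(OC)C[C@@]23COC(=O)C2CCC4(c5ccco5)OC(=S)OC34[C@@](C)(CC(=O)OC)[C@@H]1C
F3 | step 14 | racemic 1-(3-bromofuran-2-yl)prop-2-en-1-ol | C=CC(O)c1occc1Br
F4 | step 14 | 1-(3-bromofuran-2-yl)prop-2-en-1-one | C=CC(=O)c1occc1Br
F5 | step 14 | bromo diketone (15 with bromine on furan carbon C15) | O=C1[C@@]2(COC(=O)C2CCC(=O)c3occc3Br)CC(OC)(OC)[C@@H](C)[C@]1(C)CC(=O)OC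
F6 | step 14 | bromo tricycle (17 with bromine on furan carbon C15) | COC1(OC)C[C@@]23COC(=O)C2CCC(c4occc4Br)=C3[C@@](C)(CC(=O)OC)[C@@H]1C
F7 | step 14 | selenide (18 with bromine on furan carbon C15) | COC1(OC)C[C@@]23COC(=O)C2([Se]c5ccccc5)CCC(c4occc4Br)=C3[C@@](C)(CC(=O)OC)[C@@H]1C
F8 | step 14 | bromo diene (19 with bromine on furan carbon C15) | COC1(OC)C[C@@]23COC(=O)C2=CCC(c4occc4Br)=C3[C@@](C)(CC(=O)OC)[C@@H]1C
F9 | step 14 | ketal dienone (C1 dimethyl ketal of 23) | COC1(OC)C[C@@]23COC(=O)C2=CCC4=C3[C@@](C)(CC(=O)c5ccoc54)[C@@H]1C
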